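**Retrosynthetic overview**
- The target comes from its 6,8-dimethoxy lactone by chelation-controlled removal of the 8-O-methyl group.
- The lactone ring is the only ring made (the benzene ring is bought). Its C8a–C1 bond is closed by a visible-light alkoxycarbonyl-radical cyclisation of the oxalate of the (S)-2-hydroxypropyl arm onto the one free ring position.
- The C4a–C4 bond comes from a nickel/photoredox cross-electrophile coupling of an aryl bromide with (S)-propylene oxide, which supplies C3.
- The C7 side chain comes from metalation of 1-bromo-3,5-dimethoxybenzene between its methoxy groups, opening of methyl (S)-glycidate (which supplies the acetoxy carbon), MeMgBr addition and acetylation.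

Assumption: the SMILES is taken as drawn, which reads as S at the lactone carbinol carbon (C3) and S at the acetoxy-bearing carbon of the side chain.

**Step 1**
Reactants: 1 (1-bromo-3,5-dimethoxybenzene) + 2 (methyl (S)-oxirane-2-carboxylate)
Product: 6 (S)-1-(4-bromo-2,6-dimethoxyphenyl)-3-methylbutane-2,3-diol, via aryllithium 3 (not isolated), via arylmagnesium bromide 4 (not isolated), via hydroxy ester 5 (not isolated)
Conditions: LiN(iPr)2, THF, −78 °C; MgBr2·OEt2, −78 → −40 °C; CuI (10 mol%), 2, −40 °C; MeMgBr (4 equiv), −40 → 0 °C; aq NH4Cl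
Reagents that add atoms: methylmagnesium bromide (MeMgBr), C[Mg]Br
Why: Directed ortho-metalation at the position flanked by both methoxy groups, transmetalation to magnesium and copper-catalysed SN2 opening of the glycidate at its unsubstituted CH2 give 5 with the purchased stereocentre untouched (S), and double Grignard addition to the ester then builds the tertiary carbinol.

**Step 2**
Reactants: 6 ((S)-1-(4-bromo-2,6-dimethoxyphenyl)-3-methylbutane-2,3-diol)
Product: 7 (S)-1-(4-bromo-2,6-dimethoxyphenyl)-3-hydroxy-3-methylbutan-2-yl acetate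
Conditions: Ac2O (1.2 equiv), pyridine, DMAP (5 mol%), CH2Cl2, 0 °C
Reagents that add atoms: acetic anhydride (Ac2O), CC(=O)OC(C)=O
Why: DMAP-catalysed acylation is selective for the secondary hydroxyl because the neighbouring tertiary carbinol is too hindered to react at 0 °C, and no stereocentre is touched.

**Step 3**
Reactants: 7 ((S)-1-(4-bromo-2,6-dimethoxyphenyl)-3-hydroxy-3-methylbutan-2-yl acetate) + 8 ((S)-2-methyloxirane)
Product: 10 (S)-3-hydroxy-1-{4-[(S)-2-hydroxypropyl]-2,6-dimethoxyphenyl}-3-methylbutan-2-yl acetate, via iodohydrin 9 (not isolated)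
Conditions: 8 (3 equiv), NiBr2(dme) (10 mol%), 4,4'-di-tert-butyl-2,2'-bipyridine (12 mol%), 4CzIPN (2 mol%), NaI (0.5 equiv), Et3N·HCl (1 equiv), Hantzsch ester (1.5 equiv), DMA, sealed tube, 450 nm LEDs, 25 °C
Reagents that add atoms: none
Why: Nickel/photoredox cross-electrophile coupling of an aryl bromide with an epoxide by the iodohydrin pathway, in which iodide opens 8 at its CH2 terminus to 9, the photoreduced nickel catalyst turns the carbon–iodine bond into a primary radical that is captured by the aryl–nickel species and reductively eliminated, so the carbinol stereocentre bought in 8 is never involved and stays S.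

**Step 4**
Reactants: 10 ((S)-3-hydroxy-1-{4-[(S)-2-hydroxypropyl]-2,6-dimethoxyphenyl}-3-methylbutan-2-yl acetate)
Product: 13 (S)-1-[(S)-6,8-dimethoxy-3-methyl-1-oxoisochroman-7-yl]-3-hydroxy-3-methylbutan-2-yl acetate, via chlorooxalate 11 (not isolated), via N-phthalimidoyl oxalate 12 (not isolated)
Conditions: (COCl)2 (1.5 equiv), CH2Cl2, −40 °C, evaporate; N-hydroxyphthalimide, pyridine, CH2Cl2, 0 °C; fac-Ir(ppy)3 (1 mol%), MeCN, 450 nm LEDs, 25 °C
Reagents that add atoms: oxalyl chloride, O=C(Cl)C(Cl)=O
Why: Proposed new method: single-electron reduction of the redox-active oxalate 12 by excited fac-Ir(ppy)3 releases CO2 and phthalimide anion and leaves a secondary alkoxycarbonyl radical that loses CO2 only slowly, so it adds to the ortho ring carbon (both ortho sites are equivalent and no other ring C–H exists) to close the six-membered lactone and give a cyclohexadienyl radical stabilised by both methoxy groups, which the tetravalent iridium formed in the quenching step oxidises to the arenium ion that loses a proton in a redox-neutral cycle; the closest known reactions are the 5-exo cyclisations of alkoxycarbonyl radicals from N-phthalimidoyl oxalates onto alkenes and the homolytic aromatic substitutions of acyl and carbamoyl radicals, and no stereocentre is formed or touched.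

**Step 5**
Reactants: 13 ((S)-1-[(S)-6,8-dimethoxy-3-methyl-1-oxoisochroman-7-yl]-3-hydroxy-3-methylbutan-2-yl acetate)
Product: 14 (S)-3-hydroxy-1-[(S)-8-hydroxy-6-methoxy-3-methyl-1-oxoisochroman-7-yl]-3-methylbutan-2-yl acetate (CNP0209219.1)
Conditions: BCl3 (3 equiv), CH2Cl2, −78 °C; aq NaHCO3
Reagents that add atoms: none
Why: Chelation-controlled Lewis-acid ether cleavage, in which BCl3 bridges the lactone carbonyl and the peri 8-methoxy oxygen so that chloride removes only that methyl group, the 6-methoxy group is not chelated, and at −78 °C the acetate and the inductively deactivated tertiary alcohol survive with both stereocentres untouched.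

**Compound list**
1 | 1-bromo-3,5-dimethoxybenzene | COc1cc(Br)cc(OC)c1 | starting material
2 | methyl (S)-oxirane-2-carboxylate (methyl (S)-glycidate) | COC(=O)[C@@H]1CO1 | starting material
3 | (4-bromo-2,6-dimethoxyphenyl)lithium | [Li]c1c(OC)cc(Br)cc1OC | intermediate
4 | (4-bromo-2,6-dimethoxyphenyl)magnesium bromide | Br[Mg]c1c(OC)cc(Br)cc1OC | intermediate
5 | methyl (S)-3-(4-bromo-2,6-dimethoxyphenyl)-2-hydroxypropanoate (present as its magnesium alkoxide) | COc1cc(Br)cc(OC)c1C[C@H](O)C(=O)OC | intermediate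
6 | (S)-1-(4-bromo-2,6-dimethoxyphenyl)-3-methylbutane-2,3-diol | COc1cc(Br)cc(OC)c1C[C@H](O)C(C)(C)O | intermediate
7 | (S)-1-(4-bromo-2,6-dimethoxyphenyl)-3-hydroxy-3-methylbutan-2-yl acetate | COc1cc(Br)cc(OC)c1C[C@H](OC(C)=O)C(C)(C)O | intermediate
8 | (S)-2-methyloxirane ((S)-propylene oxide) | C[C@H]1CO1 | starting material
9 | (S)-1-iodopropan-2-ol | C[C@H](O)CI | intermediate
10 | (S)-3-hydroxy-1-{4-[(S)-2-hydroxypropyl]-2,6-dimethoxyphenyl}-3-methylbutan-2-yl acetate | COc1cc(C[C@H](C)O)cc(OC)c1C[C@H](OC(C)=O)C(C)(C)O | intermediate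
11 | (S)-1-{4-[(S)-2-acetoxy-3-hydroxy-3-methylbutyl]-3,5-dimethoxyphenyl}propan-2-yl 2-chloro-2-oxoacetate | COc1cc(C[C@H](C)OC(=O)C(Cl)=O)cc(OC)c1C[C@H](OC(C)=O)C(C)(C)O | intermediate
12 | (S)-1-{4-[(S)-2-acetoxy-3-hydroxy-3-methylbutyl]-3,5-dimethoxyphenyl}propan-2-yl 1,3-dioxoisoindolin-2-yl oxalate | COc1cc(C[C@H](C)OC(=O)C(=O)ON2C(=O)c3ccccc3C2=O)cc(OC)c1C[C@H](OC(C)=O)C(C)(C)O | intermediate
13 | (S)-1-[(S)-6,8-dimethoxy-3-methyl-1-oxoisochroman-7-yl]-3-hydroxy-3-methylbutan-2-yl acetate | COc1cc2c(c(OC)c1C[C@H](OC(C)=O)C(C)(C)O)C(=O)O[C@@H](C)C2 | intermediate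
14 | (S)-3-hydroxy-1-[(S)-8-hydroxy-6-methoxy-3-methyl-1-oxoisochroman-7-yl]-3-methylbutan-2-yl acetate | COc1cc2c(c(O)c1C[C@H](OC(C)=O)C(C)(C)O)C(=O)O[C@@H](C)C2 | target

**Step count and risks**
Total step count: 5. Longest linear sequence: 5 (1 → 6 → 7 → 10 → 13 → 14). The three steps most likely to fail are step 4 (highest risk, new reaction), step 3 and step 5.

Step 3 may suffer from protodehalogenation of the aryl bromide, from reduction of the iodohydrin, or from a minor branched isomer if iodide opens 8 at the substituted carbon. The fallback sets out from 1 and comes back to the route at 10. It swaps the order of the two side arms so that classical organolithium chemistry can be used: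
- n-BuLi (THF, −78 °C) converts 1 into (3,5-dimethoxyphenyl)lithium F1, which opens 8 at its CH2 terminus (CuI 10 mol%, −40 → 0 °C) to give (S)-1-(3,5-dimethoxyphenyl)propan-2-ol F2.
- TBSCl and imidazole in DMF give the tert-butyldimethylsilyl ether F3.
- n-BuLi (THF, 0 °C) metalates F3 between the methoxy groups to the aryllithium F4. MgBr2·OEt2 turns it into the arylmagnesium bromide F5, CuI-catalysed opening of 2 gives the hydroxy ester F6, and MeMgBr in the same flask gives the diol F7.
- Ac2O, pyridine and DMAP acetylate the secondary alcohol to the acetate F8, and HF·pyridine (THF, 0 °C) removes the silyl group to give 10.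

Step 4 is new chemistry. The alkoxycarbonyl radical may add too slowly to the electron-rich ring, lose CO2, or be reduced to a formate. The fallback uses known chemistry, sets out from 10 and comes back at 13. NBS (MeCN, 0 °C) brominates the only free, doubly activated ring position to give (S)-1-{3-bromo-4-[(S)-2-hydroxypropyl]-2,6-dimethoxyphenyl}-3-hydroxy-3-methylbutan-2-yl acetate F9. Palladium-catalysed carbonylative lactonisation (Pd(OAc)2 5 mol%, Xantphos, CO 1 atm, Et3N, toluene, 90 °C) then closes the six-membered lactone through the neighbouring secondary alcohol.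

Step 5 may fail if the tertiary alcohol ionises with help from the neighbouring acetate, which would move or lose the acetyl group. The fallback sets out from 13 and comes back at 14. It changes the order so that the demethylation is run on the free diol:
- K2CO3 in MeOH (0 °C) removes the acetate to give the diol lactone F10.
- BCl3 (CH2Cl2, −78 °C) ties the vicinal diol up as a cyclic chloroboronate and cleaves the chelated 8-O-methyl group to give the triol F11.
- Ac2O, pyridine and DMAP acetylate the phenol and the secondary alcohol to the diacetate F12.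
- Pyrrolidine (1.1 equiv, CH2Cl2, 0 °C) cleaves only the aryl acetate and gives 14.

**Further compounds**
F1 | step 3 | (3,5-dimethoxyphenyl)lithium | [Li]c1cc(OC)cc(OC)c1
F2 | step 3 | (S)-1-(3,5-dimethoxyphenyl)propan-2-ol | COc1cc(C[C@H](C)O)cc(OC)c1
F3 | step 3 | tert-butyl{[(S)-1-(3,5-dimethoxyphenyl)propan-2-yl]oxy}dimethylsilane | COc1cc(C[C@H](C)O[Si](C)(C)C(C)(C)C)cc(OC)c1
F4 | step 3 | {4-[(S)-2-(tert-butyldimethylsilyloxy)propyl]-2,6-dimethoxyphenyl}lithium | [Li]c1c(OC)cc(C[C@H](C)O[Si](C)(C)C(C)(C)C)cc1OC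
F5 | step 3 | {4-[(S)-2-(tert-butyldimethylsilyloxy)propyl]-2,6-dimethoxyphenyl}magnesium bromide | Br[Mg]c1c(OC)cc(C[C@H](C)O[Si](C)(C)C(C)(C)C)cc1OC
F6 | step 3 | methyl (S)-3-{4-[(S)-2-(tert-butyldimethylsilyloxy)propyl]-2,6-dimethoxyphenyl}-2-hydroxypropanoate | COc1cc(C[C@H](C)O[Si](C)(C)C(C)(C)C)cc(OC)c1C[C@H](O)C(=O)OC
F7 | step 3 | (S)-1-{4-[(S)-2-(tert-butyldimethylsilyloxy)propyl]-2,6-dimethoxyphenyl}-3-methylbutane-2,3-diol | COc1cc(C[C@H](C)O[Si](C)(C)C(C)(C)C)cc(OC)c1C[C@H](O)C(C)(C)O
F8 | step 3 | (S)-1-{4-[(S)-2-(tert-butyldimethylsilyloxy)propyl]-2,6-dimethoxyphenyl}-3-hydroxy-3-methylbutan-2-yl acetate | COc1cc(C[C@H](C)O[Si](C)(C)C(C)(C)C)cc(OC)c1C[C@H](OC(C)=O)C(C)(C)O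
F9 | step 4 | (S)-1-{3-bromo-4-[(S)-2-hydroxypropyl]-2,6-dimethoxyphenyl}-3-hydroxy-3-methylbutan-2-yl acetate | COc1cc(C[C@H](C)O)c(Br)c(OC)c1C[C@H](OC(C)=O)C(C)(C)O
F10 | step 5 | (S)-7-[(S)-2,3-dihydroxy-3-methylbutyl]-6,8-dimethoxy-3-methylisochroman-1-one | COc1cc2c(c(OC)c1C[C@H](O)C(C)(C)O)C(=O)O[C@@H](C)C2
F11 | step 5 | (S)-7-[(S)-2,3-dihydroxy-3-methylbutyl]-8-hydroxy-6-methoxy-3-methylisochroman-1-one | COc1cc2c(c(O)c1C[C@H](O)C(C)(C)O)C(=O)O[C@@H](C)C2
F12 | step 5 | (S)-7-[(S)-2-acetoxy-3-hydroxy-3-methylbutyl]-6-methoxy-3-methyl-1-oxoisochroman-8-yl acetate | COc1cc2c(c(OC(C)=O)c1C[C@H](OC(C)=O)C(C)(C)O)C(=O)O[C@@H](C)C2
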